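**Retrosynthetic overview** (labdane numbering: ring A = C1–C5 and C10, ring B = C5–C10, side chain C11–C16 on C9)

1. End-game simplifications: the oxirane comes from Sharpless epoxidation of the C13=C14 allylic alcohol, the C8 methylidene from a C8 carbinol via the ketone, and a C1=C2 double bond is added retrosynthetically (hydrogenated after the key step).
2. Key disconnection: rings A and B are opened together by a retro-[4+2] across C3–C4 and C5–C10, giving an acyclic triene in which a (Z)-diene C3=C2–C1=C10(CH3) and an (E)-α-methyl enoate C4=C5 are joined by the chain C6–C9.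
3. Enabling feature: in ring A the ester-bearing C4 and the ring-fusion carbon C5 are adjacent and lie between the two bonds (an α-methylacrylate retron), the remaining ring A path C10–C1–C2–C3 is a diene once C1=C2 is present, ring B is six-membered (a four-carbon tether), and the cis C5/C10 ring fusion is what a (Z)-diene delivers.
4. The triene comes from a catalytic asymmetric hetero-Diels–Alder union (C8–C9 and O–C2) of a C4–C8 aldehyde with a geraniol-derived methoxy diene, geraniol supplying C15–C11, C9, C10, C20 and C1; the dihydropyran sets C8 and C9, locks the C1=C10 geometry, and is opened by a lactol Wittig reaction.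
5. Ring order: temporary dihydropyran (step 7, opened in step 9), then rings A and B in one step (step 10), then the oxirane (step 15).

Key step: step 10

Assumption (remark on the chemistry): the given descriptors are read as a labdane-type skeleton with a cis-fused decalin (H-5, CH3-10, the C4 ester and the C9 side chain on one face), (4S,5S,9S,10R,13R,14R); the route is built for exactly this isomer. TBDPS = tert-butyldiphenylsilyl.

**Step 1**
Reactants: 1 geraniol
Product: 2 tert-butyl{[(2E)-3,7-dimethylocta-2,6-dien-1-yl]oxy}diphenylsilane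
Conditions: t-BuPh2SiCl, imidazole, DMF, 0 °C → rt
Reagents that add atoms: tert-butyl(chloro)diphenylsilane, CC(C)(C)[Si](Cl)(c1ccccc1)c1ccccc1
Why: Imidazole-promoted silyl ether formation at a primary allylic alcohol; the bulky TBDPS ether should survive every later step up to fluoride cleavage, and the allylic oxygen keeps the 2,3-alkene the less electron-rich one in step 2.

**Step 2**
Reactants: 2 geranyl TBDPS ether
Product: 3 (2E,6E)-8-(TBDPS-oxy)-2,6-dimethylocta-2,6-dien-1-ol
Conditions: SeO2 (0.2 equiv), t-BuOOH (3 equiv), salicylic acid (0.1 equiv), CH2Cl2, rt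
Reagents that add atoms: tert-butyl hydroperoxide, CC(C)(C)OO (the oxygen atom is relayed through catalytic SeO2, O=[Se]=O)
Why: Sharpless catalytic SeO2 allylic oxidation (ene reaction, then [2,3]-sigmatropic shift) should attack the more electron-rich terminal trisubstituted alkene at its (E)-methyl group and give the (6E)-allylic alcohol; any aldehyde 4 formed by over-oxidation is simply carried into step 3.

**Step 3**
Reactants: 3 allylic alcohol
Product: 4 (2E,6E)-8-(TBDPS-oxy)-2,6-dimethylocta-2,6-dienal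
Conditions: MnO2 (activated, excess), CH2Cl2, rt
Reagents that add atoms: none
Why: MnO2 oxidation is selective for the allylic alcohol and should give the (E)-enal without E/Z isomerisation.

**Step 4**
Reactants: 4 enal
Product: 5 tert-butyl{[(2E,6E,8E)-9-methoxy-3,7-dimethylnona-2,6,8-trien-1-yl]oxy}diphenylsilane
Conditions: MeOCH2PPh3Cl, KN(SiMe3)2, THF, −78 → 0 °C; then 4, −78 °C → rt; chromatography on Et3N-deactivated silica
Reagents that add atoms: (methoxymethyl)triphenylphosphonium chloride, COC[P+](c1ccccc1)(c1ccccc1)c1ccccc1.[Cl-]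
Why: Wittig methoxymethylenation of the enal gives the 1-methoxy diene; the (8E)-enol ether is the isomer taken on, since only it can reach the s-cis geometry needed in step 7, and the (6E)-geometry inherited from geraniol is untouched.

**Step 5**
Reactants: 6 2,3-dihydrofuran
Product: 9 methyl (2E)-6-hydroxy-2-methylhex-2-enoate, via oxolan-2-ol 7 (not isolated), via 4-hydroxybutanal 8 (not isolated)
Conditions: 0.2 M aq. HCl, 0 °C → rt; NaHCO3 to pH 7; then Ph3P=C(CH3)CO2Me, CH2Cl2, rt → 40 °C
Reagents that add atoms: water, O; methyl 2-(triphenylphosphoranylidene)propanoate, COC(=O)C(C)=P(c1ccccc1)(c1ccccc1)c1ccccc1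
Why: Acid-catalysed hydration of the enol ether gives the lactol, whose open-chain tautomer should undergo E-selective Wittig olefination with the stabilised ylide, fixing the (E)-α-methyl enoate that later defines the C4/C5 relationship.

**Step 6**
Reactants: 9 hydroxy enoate
Product: 10 methyl (2E)-2-methyl-6-oxohex-2-enoate
Conditions: Dess–Martin periodinane, CH2Cl2, 0 °C → rt
Reagents that add atoms: none
Why: Dess–Martin oxidation of a primary alcohol to the aldehyde under neutral conditions that leave the enoate untouched.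

**Step 7**
Reactants: 5 methoxy diene; 10 aldehyde
Product: 11 methyl (2E)-5-[(2R,3R,6R)-3-{(3E)-5-(TBDPS-oxy)-3-methylpent-3-en-1-yl}-6-methoxy-4-methyl-3,6-dihydro-2H-pyran-2-yl]-2-methylpent-2-enoate
Conditions: CrCl(L) (5 mol %; L = dianion of (1S,2R)-1-{[3-(1-adamantyl)-2-hydroxy-5-methylbenzylidene]amino}indan-2-ol, C27H29NO2; trivalent chromium), 4 Å molecular sieves, equimolar 5 and 10, neat, rt
Reagents that add atoms: none
Why: Jacobsen catalytic asymmetric hetero-Diels–Alder reaction of a 1-alkoxy diene with an aldehyde, a cycloaddition in which every atom of both partners ends up in the product; the endo transition state should give the all-cis dihydropyran (C7 and C11 chains cis on the ring, i.e. the syn C8-oxygen/C9-side-chain relationship of the open chain), the facial preference of the (1S,2R)-ligand series is expected to set C8 as R and thereby C9 as R, and the ring locks C10=C1 in the Z geometry.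

**Step 8**
Reactants: 11 dihydropyran methyl acetal
Product: 12 methyl (2E)-5-[(2R,3R)-3-{(3E)-5-(TBDPS-oxy)-3-methylpent-3-en-1-yl}-6-hydroxy-4-methyl-3,6-dihydro-2H-pyran-2-yl]-2-methylpent-2-enoate (both anomers)
Conditions: pyridinium p-toluenesulfonate (0.1 equiv), acetone/H2O (5:1), 0 °C → rt
Reagents that add atoms: water, O
Why: Mild acid hydrolysis of the allylic methyl acetal through the conjugated oxocarbenium ion; only the anomeric centre, which is lost in step 9, is affected.

**Step 9**
Reactants: 12 lactol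
Product: 14 methyl (2E,6R,7R,8Z)-7-{(3E)-5-(TBDPS-oxy)-3-methylpent-3-en-1-yl}-6-hydroxy-2,8-dimethylundeca-2,8,10-trienoate, via open-chain hydroxy enal 13 (not isolated)
Conditions: Ph3PCH3Br (3.0 equiv), n-BuLi (2.8 equiv), THF, 0 °C; then 12, −78 → 0 °C; aq. NH4Cl quench at 0 °C
Reagents that add atoms: methyltriphenylphosphonium bromide, C[P+](c1ccccc1)(c1ccccc1)c1ccccc1.[Br-]
Why: Wittig methylenation of a lactol through its open-chain hydroxy-enal tautomer carries the ring-enforced (Z)-geometry into the diene, and the lithium alkoxide at low temperature is not expected to add to the hindered α-methyl enoate.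

**Step 10**
Reactants: 14 triene
Product: 15 methyl (1S,4aS,5R,6R,8aS)-5-{(3E)-5-(TBDPS-oxy)-3-methylpent-3-en-1-yl}-6-hydroxy-1,4a-dimethyl-1,2,4a,5,6,7,8,8a-octahydronaphthalene-1-carboxylate
Conditions: PhMe (0.01 M), BHT (0.1 equiv), degassed, sealed tube, 170–180 °C
Reagents that add atoms: none
Why: Thermal type 1 intramolecular Diels–Alder reaction: a concerted suprafacial [4+2] cycloaddition in which the (Z)-diene C3=C2–C1=C10 and the enoate C4=C5 of the 1,3,9-decatriene form C3–C4 and C5–C10 in one event, the closest known reaction type being the thermal cyclisation of (Z)-diene undeca-2,8,10-trienoates to cis-fused octalins. Ring A closes as the new cyclohexene of the cycloaddition and ring B as the six-membered carbocycle spanned by the tether C6–C9, which lies exo in a chair-like fold with the C8 hydroxyl and the C9 side chain equatorial. Because the tether sits on the inside (Z) position of the diene it can reach only the cis-fused transition state, which is also the ester-endo one, so H-5 and CH3-10 should come out cis. The (E)-geometry of the enoate is transferred suprafacially to C4, placing the ester cis to H-5 and hence on the face of CH3-10. C5 and C10 are set relative to the existing C9 centre by allylic 1,3-strain: the C9–H bond lies in the diene plane facing C2, the side chain points away from the dienophile, and the C5–C10 bond forms on the face that leaves the side chain cis to CH3-10. The step needs cis-fusion, π-facial control and a cycloaddition faster than the [1,5]-hydrogen shift open to (Z)-dienes; the first two are secured by the (Z)-C1=C10 geometry from step 7 and by the C9 stereocentre, the last by the conformational bias of the trisubstituted tether and the lowest temperature that gives turnover.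

**Step 11**
Reactants: 15 octalin
Product: 16 methyl (1S,4aS,5R,6R,8aS)-5-{(3E)-5-(TBDPS-oxy)-3-methylpent-3-en-1-yl}-6-hydroxy-1,4a-dimethyldecahydronaphthalene-1-carboxylate
Conditions: H2 (3 atm), RhCl(PPh3)3 (10 mol %), PhH/EtOH (1:1), rt
Reagents that add atoms: none
Why: Homogeneous hydrogenation with Wilkinson's catalyst should reduce the cis-disubstituted ring alkene and spare the trisubstituted side-chain alkene, which binds rhodium far more weakly; no stereocentre is formed.

**Step 12**
Reactants: 16 secondary alcohol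
Product: 17 methyl (1S,4aS,5R,8aS)-5-{(3E)-5-(TBDPS-oxy)-3-methylpent-3-en-1-yl}-1,4a-dimethyl-6-oxodecahydronaphthalene-1-carboxylate
Conditions: Dess–Martin periodinane, pyridine, CH2Cl2, 0 °C → rt
Reagents that add atoms: none
Why: Pyridine-buffered Dess–Martin oxidation should give the C8 ketone without epimerising the adjacent C9 centre.

**Step 13**
Reactants: 17 ketone
Product: 18 methyl (1S,4aR,5S,8aS)-5-{(3E)-5-(TBDPS-oxy)-3-methylpent-3-en-1-yl}-1,4a-dimethyl-6-methylidenedecahydronaphthalene-1-carboxylate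
Conditions: Zn, CH2Br2, TiCl4 (Lombardo reagent, pre-formed in THF at 5 °C), CH2Cl2, 0 °C → rt
Reagents that add atoms: dibromomethane, BrCBr
Why: Takai–Lombardo methylenation with the non-basic zinc/titanium methylene reagent should convert the enolisable ketone into the exocyclic alkene without epimerising C9 and without touching the ester.

**Step 14**
Reactants: 18 silyl ether
Product: 19 methyl (1S,4aR,5S,8aS)-5-[(3E)-5-hydroxy-3-methylpent-3-en-1-yl]-1,4a-dimethyl-6-methylidenedecahydronaphthalene-1-carboxylate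
Conditions: Bu4NF, THF, 0 °C → rt
Reagents that add atoms: none
Why: Fluoride cleavage of the silyl ether, driven by Si–F bond formation, frees the allylic alcohol and leaves the hindered methyl ester alone.

**Step 15**
Reactants: 19 allylic alcohol
Product: 20 methyl (1S,4aR,5S,8aS)-5-{2-[(2R,3R)-3-(hydroxymethyl)-2-methyloxiran-2-yl]ethyl}-1,4a-dimethyl-6-methylidenedecahydronaphthalene-1-carboxylate (target)
Conditions: Ti(OiPr)4 (0.1 equiv), D-(−)-diethyl tartrate (0.12 equiv), t-BuOOH (2 equiv, in decane), 4 Å molecular sieves, CH2Cl2, −20 °C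
Reagents that add atoms: tert-butyl hydroperoxide, CC(C)(C)OO
Why: Sharpless asymmetric epoxidation: the titanium tartrate complex binds the allylic alcohol and delivers oxygen to one face of the (E)-alkene under reagent control, D-(−)-tartrate giving the (2R,3R)-epoxy alcohol (13R,14R), while the isolated exocyclic alkene is inert.

**Compound list**

1 | geraniol, (2E)-3,7-dimethylocta-2,6-dien-1-ol | CC(C)=CCC/C(C)=C/CO | starting material
2 | tert-butyl{[(2E)-3,7-dimethylocta-2,6-dien-1-yl]oxy}diphenylsilane | CC(C)=CCC/C(C)=C/CO[Si](c1ccccc1)(c1ccccc1)C(C)(C)C | intermediate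
3 | (2E,6E)-8-(TBDPS-oxy)-2,6-dimethylocta-2,6-dien-1-ol | OC/C(C)=C/CC/C(C)=C/CO[Si](c1ccccc1)(c1ccccc1)C(C)(C)C | intermediate
4 | (2E,6E)-8-(TBDPS-oxy)-2,6-dimethylocta-2,6-dienal | O=C/C(C)=C/CC/C(C)=C/CO[Si](c1ccccc1)(c1ccccc1)C(C)(C)C | intermediate
5 | tert-butyl{[(2E,6E,8E)-9-methoxy-3,7-dimethylnona-2,6,8-trien-1-yl]oxy}diphenylsilane | CO/C=C/C(C)=C/CC/C(C)=C/CO[Si](c1ccccc1)(c1ccccc1)C(C)(C)C | intermediate
6 | 2,3-dihydrofuran | C1=COCC1 | starting material
7 | oxolan-2-ol (forms in the flask) | OC1CCCO1 | intermediate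
8 | 4-hydroxybutanal (open-chain tautomer of 7, forms in the flask) | OCCCC=O | intermediate
9 | methyl (2E)-6-hydroxy-2-methylhex-2-enoate | COC(=O)/C(C)=C/CCCO | intermediate
10 | methyl (2E)-2-methyl-6-oxohex-2-enoate | COC(=O)/C(C)=C/CCC=O | intermediate
11 | methyl (2E)-5-[(2R,3R,6R)-3-{(3E)-5-(TBDPS-oxy)-3-methylpent-3-en-1-yl}-6-methoxy-4-methyl-3,6-dihydro-2H-pyran-2-yl]-2-methylpent-2-enoate | COC(=O)/C(C)=C/CC[C@H]1O[C@@H](OC)C=C(C)[C@H]1CC/C(C)=C/CO[Si](c1ccccc1)(c1ccccc1)C(C)(C)C | intermediate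
12 | methyl (2E)-5-[(2R,3R)-3-{(3E)-5-(TBDPS-oxy)-3-methylpent-3-en-1-yl}-6-hydroxy-4-methyl-3,6-dihydro-2H-pyran-2-yl]-2-methylpent-2-enoate (both anomers) | COC(=O)/C(C)=C/CC[C@H]1OC(O)C=C(C)[C@H]1CC/C(C)=C/CO[Si](c1ccccc1)(c1ccccc1)C(C)(C)C | intermediate
13 | methyl (2E,6R,7R,8Z)-7-{(3E)-5-(TBDPS-oxy)-3-methylpent-3-en-1-yl}-6-hydroxy-2,8-dimethyl-10-oxodeca-2,8-dienoate (open-chain tautomer of 12, forms in the flask) | COC(=O)/C(C)=C/CC[C@@H](O)[C@H](CC/C(C)=C/CO[Si](c1ccccc1)(c1ccccc1)C(C)(C)C)/C(C)=C\C=O | intermediate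
14 | methyl (2E,6R,7R,8Z)-7-{(3E)-5-(TBDPS-oxy)-3-methylpent-3-en-1-yl}-6-hydroxy-2,8-dimethylundeca-2,8,10-trienoate | COC(=O)/C(C)=C/CC[C@@H](O)[C@H](CC/C(C)=C/CO[Si](c1ccccc1)(c1ccccc1)C(C)(C)C)/C(C)=C\C=C | intermediate
15 | methyl (1S,4aS,5R,6R,8aS)-5-{(3E)-5-(TBDPS-oxy)-3-methylpent-3-en-1-yl}-6-hydroxy-1,4a-dimethyl-1,2,4a,5,6,7,8,8a-octahydronaphthalene-1-carboxylate | O[C@@H]1CC[C@H]2[C@](C)(C=CC[C@]2(C)C(=O)OC)[C@H]1CC/C(C)=C/CO[Si](c1ccccc1)(c1ccccc1)C(C)(C)C | intermediate
16 | methyl (1S,4aS,5R,6R,8aS)-5-{(3E)-5-(TBDPS-oxy)-3-methylpent-3-en-1-yl}-6-hydroxy-1,4a-dimethyldecahydronaphthalene-1-carboxylate | O[C@@H]1CC[C@H]2[C@](C)(CCC[C@]2(C)C(=O)OC)[C@H]1CC/C(C)=C/CO[Si](c1ccccc1)(c1ccccc1)C(C)(C)C | intermediate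
17 | methyl (1S,4aS,5R,8aS)-5-{(3E)-5-(TBDPS-oxy)-3-methylpent-3-en-1-yl}-1,4a-dimethyl-6-oxodecahydronaphthalene-1-carboxylate | O=C1CC[C@H]2[C@](C)(CCC[C@]2(C)C(=O)OC)[C@H]1CC/C(C)=C/CO[Si](c1ccccc1)(c1ccccc1)C(C)(C)C | intermediate
18 | methyl (1S,4aR,5S,8aS)-5-{(3E)-5-(TBDPS-oxy)-3-methylpent-3-en-1-yl}-1,4a-dimethyl-6-methylidenedecahydronaphthalene-1-carboxylate | C=C1CC[C@H]2[C@](C)(CCC[C@]2(C)C(=O)OC)[C@H]1CC/C(C)=C/CO[Si](c1ccccc1)(c1ccccc1)C(C)(C)C | intermediate
19 | methyl (1S,4aR,5S,8aS)-5-[(3E)-5-hydroxy-3-methylpent-3-en-1-yl]-1,4a-dimethyl-6-methylidenedecahydronaphthalene-1-carboxylate | C=C1CC[C@H]2[C@](C)(CCC[C@]2(C)C(=O)OC)[C@H]1CC/C(C)=C/CO | intermediate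
20 | methyl (1S,4aR,5S,8aS)-5-{2-[(2R,3R)-3-(hydroxymethyl)-2-methyloxiran-2-yl]ethyl}-1,4a-dimethyl-6-methylidenedecahydronaphthalene-1-carboxylate | C=C1CC[C@H]2[C@](C)(CCC[C@]2(C)C(=O)OC)[C@H]1CC[C@@]1(C)O[C@@H]1CO | target

**Step count**

Total step count: 15. Longest linear sequence: 13 steps (steps 1–4 and 7–15, from geraniol).

**Steps most likely to fail**

1. Step 10. The cycloaddition has to build two quaternary centres from a (Z)-diene and a trisubstituted enoate. It may be outrun by the [1,5]-hydrogen shift of the (Z)-diene or by thermal decomposition, and π-facial control may erode at the temperature required.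
Fallback (sets out from 14, returns to the route at 15): i-Bu2AlH (CH2Cl2, −78 °C) should reduce the enoate of 14 to the triene-1,6-diol F1. MnO2 should then oxidise only the allylic primary hydroxyl to the hydroxy trienal F2. Me2AlCl (2.2 equiv, CH2Cl2, −78 → −20 °C, one equivalent being taken up by the hydroxyl) should promote the intramolecular Diels–Alder reaction of this more reactive enal at a temperature where the hydrogen shift cannot compete, through the same aldehyde-endo, cis-fused transition state, giving the bicyclic hydroxy aldehyde F3. Pinnick oxidation (NaClO2, NaH2PO4, 2-methyl-2-butene, t-BuOH/H2O) to the hydroxy acid F4 and esterification with Me3SiCHN2 (MeOH/PhMe) lead back to 15.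

2. Step 7. Turnover of the unactivated aliphatic aldehyde with a mono-oxygenated diene may be slow, the enol ether may be lost to adventitious acid, or enantiocontrol may be insufficient.
Fallback (sets out from 3 and 10, returns to the route at 12): MsCl/Et3N followed by LiCl (DMF) should turn 3 into the allylic chloride F5, and Bu3SnLi (THF, −78 °C) into the allylstannane F6. Addition of F6 to aldehyde 10 under a chiral (acyloxy)borane Lewis acid [from (2,6-diisopropoxybenzoyl)tartaric acid and BH3·THF, the enantiomer that delivers the 6R carbinol; EtCN, −78 °C] should pass through an open transition state and give the syn-homoallylic alcohol F7, which carries an isopropenyl group on C9. Pd(OAc)2/1,3-bis(diphenylphosphino)propane-catalysed addition of the hydroxyl to methoxyallene (Et3N, MeCN) should give the mixed acrolein acetal F8. Ring-closing metathesis with the second-generation Grubbs catalyst RuCl2(CHPh)(PCy3)(SIMes) between the acetal vinyl group and the isopropenyl group should close the Z-locked dihydropyran acetal F9 (anomeric mixture). Hydrolysis as in step 8 then gives 12.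

3. Step 9. The C8 alkoxide may add in a conjugate sense to the enoate, or the ring-opened enal may isomerise from Z to E under the basic conditions.
Fallback (sets out from 12, returns to the route at 14): Luche reduction (NaBH4, CeCl3·7H2O, MeOH, −20 °C) of the open-chain form should give the Z-allylic diol F10, and Et3SiCl/imidazole (DMF) the bis(triethylsilyl) ether F11. Swern conditions [(COCl)2, DMSO, CH2Cl2, −78 → −30 °C, then Et3N], which oxidise a primary triethylsilyl ether directly and leave the secondary one, should give the silyloxy Z-enal F12. Ph3P=CH2 (THF, −78 → 0 °C) then meets no free alkoxide and should give the silyloxy triene F13. HF·pyridine (THF/pyridine, 0 °C) removes the triethylsilyl group to give 14.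

**Further compounds**

F1 | step 10 | (2E,6R,7R,8Z)-7-{(3E)-5-(TBDPS-oxy)-3-methylpent-3-en-1-yl}-2,8-dimethylundeca-2,8,10-triene-1,6-diol | OC/C(C)=C/CC[C@@H](O)[C@H](CC/C(C)=C/CO[Si](c1ccccc1)(c1ccccc1)C(C)(C)C)/C(C)=C\C=C
F2 | step 10 | (2E,6R,7R,8Z)-7-{(3E)-5-(TBDPS-oxy)-3-methylpent-3-en-1-yl}-6-hydroxy-2,8-dimethylundeca-2,8,10-trienal | O=C/C(C)=C/CC[C@@H](O)[C@H](CC/C(C)=C/CO[Si](c1ccccc1)(c1ccccc1)C(C)(C)C)/C(C)=C\C=C
F3 | step 10 | (1S,4aS,5R,6R,8aS)-5-{(3E)-5-(TBDPS-oxy)-3-methylpent-3-en-1-yl}-6-hydroxy-1,4a-dimethyl-1,2,4a,5,6,7,8,8a-octahydronaphthalene-1-carbaldehyde | O[C@@H]1CC[C@H]2[C@](C)(C=CC[C@]2(C)C=O)[C@H]1CC/C(C)=C/CO[Si](c1ccccc1)(c1ccccc1)C(C)(C)C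
F4 | step 10 | (1S,4aS,5R,6R,8aS)-5-{(3E)-5-(TBDPS-oxy)-3-methylpent-3-en-1-yl}-6-hydroxy-1,4a-dimethyl-1,2,4a,5,6,7,8,8a-octahydronaphthalene-1-carboxylic acid | O[C@@H]1CC[C@H]2[C@](C)(C=CC[C@]2(C)C(=O)O)[C@H]1CC/C(C)=C/CO[Si](c1ccccc1)(c1ccccc1)C(C)(C)C
F5 | step 7 | tert-butyl{[(2E,6E)-8-chloro-3,7-dimethylocta-2,6-dien-1-yl]oxy}diphenylsilane | ClC/C(C)=C/CC/C(C)=C/CO[Si](c1ccccc1)(c1ccccc1)C(C)(C)C
F6 | step 7 | tert-butyl{[(2E,6E)-3,7-dimethyl-8-(tributylstannyl)octa-2,6-dien-1-yl]oxy}diphenylsilane | CCCC[Sn](CCCC)(CCCC)C/C(C)=C/CC/C(C)=C/CO[Si](c1ccccc1)(c1ccccc1)C(C)(C)C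
F7 | step 7 | methyl (2E,6R,7R)-7-{(3E)-5-(TBDPS-oxy)-3-methylpent-3-en-1-yl}-6-hydroxy-2,8-dimethylnona-2,8-dienoate | COC(=O)/C(C)=C/CC[C@@H](O)[C@H](CC/C(C)=C/CO[Si](c1ccccc1)(c1ccccc1)C(C)(C)C)C(C)=C
F8 | step 7 | methyl (2E,6R,7R)-7-{(3E)-5-(TBDPS-oxy)-3-methylpent-3-en-1-yl}-6-[(1-methoxyprop-2-en-1-yl)oxy]-2,8-dimethylnona-2,8-dienoate (both acetal epimers) | COC(=O)/C(C)=C/CC[C@@H](OC(OC)C=C)[C@H](CC/C(C)=C/CO[Si](c1ccccc1)(c1ccccc1)C(C)(C)C)C(C)=C
F9 | step 7 | methyl (2E)-5-[(2R,3R)-3-{(3E)-5-(TBDPS-oxy)-3-methylpent-3-en-1-yl}-6-methoxy-4-methyl-3,6-dihydro-2H-pyran-2-yl]-2-methylpent-2-enoate (both anomers) | COC(=O)/C(C)=C/CC[C@H]1OC(OC)C=C(C)[C@H]1CC/C(C)=C/CO[Si](c1ccccc1)(c1ccccc1)C(C)(C)C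
F10 | step 9 | methyl (2E,6R,7R,8Z)-7-{(3E)-5-(TBDPS-oxy)-3-methylpent-3-en-1-yl}-6,10-dihydroxy-2,8-dimethyldeca-2,8-dienoate | COC(=O)/C(C)=C/CC[C@@H](O)[C@H](CC/C(C)=C/CO[Si](c1ccccc1)(c1ccccc1)C(C)(C)C)/C(C)=C\CO
F11 | step 9 | methyl (2E,6R,7R,8Z)-7-{(3E)-5-(TBDPS-oxy)-3-methylpent-3-en-1-yl}-2,8-dimethyl-6,10-bis[(triethylsilyl)oxy]deca-2,8-dienoate | COC(=O)/C(C)=C/CC[C@@H](O[Si](CC)(CC)CC)[C@H](CC/C(C)=C/CO[Si](c1ccccc1)(c1ccccc1)C(C)(C)C)/C(C)=C\CO[Si](CC)(CC)CC
F12 | step 9 | methyl (2E,6R,7R,8Z)-7-{(3E)-5-(TBDPS-oxy)-3-methylpent-3-en-1-yl}-2,8-dimethyl-10-oxo-6-[(triethylsilyl)oxy]deca-2,8-dienoate | COC(=O)/C(C)=C/CC[C@@H](O[Si](CC)(CC)CC)[C@H](CC/C(C)=C/CO[Si](c1ccccc1)(c1ccccc1)C(C)(C)C)/C(C)=C\C=O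
F13 | step 9 | methyl (2E,6R,7R,8Z)-7-{(3E)-5-(TBDPS-oxy)-3-methylpent-3-en-1-yl}-2,8-dimethyl-6-[(triethylsilyl)oxy]undeca-2,8,10-trienoate | COC(=O)/C(C)=C/CC[C@@H](O[Si](CC)(CC)CC)[C@H](CC/C(C)=C/CO[Si](c1ccccc1)(c1ccccc1)C(C)(C)C)/C(C)=C\C=C
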